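Product in the flask, the dawn run, grows at about 1.23 mM/h, as read between its first and last readings. In the dusk run, charged with 15 mM of free catalyst in place of 10 mM, it grows at about 2.22 mM/h, read the same way.

the same everywhere: starting material 0.10 M; stray impurity 4.8 mM

|  | partner | protic impurity | free catalyst | remark |
|---|---|---|---|---|
| dawn | 0.080 M | 0.030 M | 10 mM | the very flask that is asked about, followed so far |
| dusk | 0.080 M | 0.030 M | 15 mM | run made earlier |
| flask | 0.0800 M | 0.0300 M | 10 mM |  |

| run | time / h | product / % | starting material / % |
|---|---|---|---|
| dawn | 2.50 | 3.2 | 95.6 |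
| dawn | 5.00 | 6.1 | 92.1 |
| dawn | 8.00 | 10.3 | 87.9 |
| dawn | 10.0 | 13.6 | 85.3 |
| dawn | 12.0 | 14.9 | 83.0 |
| dusk | 3.00 | 5.8 | 90.0 |
| dusk | 6.00 | 14.2 | 82.7 |
| dusk | 10.0 | 22.6 | 73.9 |
| dusk | 12.0 | 27.1 | 70.5 |
| dusk | 15.0 | 32.4 | 64.5 |

(each reading ± 0.5 percentage points)

* factor on the rate of making product when 20% of the starting material are converted if free catalyst is charged twice over
* factor on the rate when 20% of the starting material are converted if free catalyst is charged at 50 mM instead

Which charge has to be known well? Starting material, partner and protic impurity stand alike in both runs, so these runs cannot weigh them. Free catalyst rose by a factor of 1.50, but the rate read rose by 1.80, more than in proportion, so some catalyst seems lost from the top of each charge. The size of that loss moves the answer: with no loss, the factor at 50 mM is 5.00. With the 3.75 mM that the two rates imply, itself a reading with scatter, it is 7.40.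

The charge of stray impurity is 4.8 mM. Taken one for one, this leaves the flask 5.20 mM of working catalyst W, the free catalyst charged minus the stray impurity charged. The dusk run then has 1.96 times as much W, against the 1.80 read. With rate proportional to W, my reckoning gives 2.92 and 8.69. The forecast gives 2.9 and 8.4, on the ground of “the stray impurity titrating 4.8 mM of catalyst”; its second value lies below mine.

The flask gives 2.96 and 8.33, from this scheme:

    starting material + free catalyst ⇌ catalyst intermediate A (K = 2.60 /M, k = 0.00340 /M/s)
    catalyst intermediate A → catalyst intermediate B (k = 6.20 × 10⁻⁴ /s)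
    partner + catalyst intermediate B → catalyst intermediate C (k = 0.330 /M/s)
    catalyst intermediate C → catalyst intermediate D (k = 6.80 × 10⁻⁴ /s)
    catalyst intermediate D ⇌ by-product + catalyst intermediate E (K = 0.0120 M, k = 8.70 × 10⁻⁴ /s)
    catalyst intermediate E → free catalyst + product (k = 0.00850 /s)
    free catalyst + stray impurity → spent catalyst (k = 0.0710 /M/s)
    partner + protic impurity → quenched reagent (k = 4.70 × 10⁻⁴ /M/s)

After 4.00 h, earlier than the 14.7 h at which 20% is converted, the flask holds 47.4% of the catalyst charged as spent catalyst, with stray impurity at 1.29% of its charge. The rate at that conversion, 0.00117 M/h, is 0.225 /h per unit of W. The flask charged at 50 mM, with its factor of 8.33, gives 0.216 /h per unit of W.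

All runs are calculated from invented constants; the scatter is artificial.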